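Ring B is disconnected at C5–C6. Because C5 is allylic to the C1=C10 alkene of ring A, a ring-A C5=C10 alkene can take up the C6 aldehyde at C5 while C1 gives up a hydrogen. One Lewis-acid carbonyl-ene step therefore closes ring B (C5–C10), sets C5 (plus a disposable C6 hydroxyl) and delivers the Δ1(10) alkene. The precursor 16 is a ring-A cyclohexene carrying at C10 the quaternary C9 (methyl, butenyl) and the C8-methyl/C6-aldehyde arm. C4 comes from an asymmetric conjugate methylation, C8 from the chiral pool, C9 from a lactone-enolate methylation; the side chain is finished by Wacker oxidation, olefination and Sharpless epoxidation.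

Key step: step 9

Numbering: ring A = C1–C5 and C10; ring B = C5–C10; C4 carries methyl and CO2Me, C8 a methyl, C9 a methyl and the side chain C11–C15.

Assumption: 1 and 4 are taken as purchasable, and in step 1 the antipode of the chiral carbene ligand that places methyl on the face giving (S)-C4 is used (the sense of induction belongs to the ligand).

Step 1
Reactants: 1 methyl 3-oxocyclohex-1-ene-1-carboxylate
Product: 3 methyl (1S)-1-methyl-3-{[(trifluoromethyl)sulfonyl]oxy}cyclohex-2-ene-1-carboxylate, via methylzinc enolate 2 (not isolated)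
Conditions: Me2Zn, Cu(OTf)2 (cat.), chiral sulfonate-bearing imidazolinium salt (carbene ligand, cat.), t-BuOMe, −30 °C; then Tf2O, −78 → 0 °C
Reagents that add atoms: dimethylzinc C[Zn]C; trifluoromethanesulfonic anhydride O=S(=O)(OS(=O)(=O)C(F)(F)F)C(F)(F)F
Why: Copper-catalysed asymmetric conjugate addition of the methylzinc reagent to the ketone-activated β-carbon of the cyclic γ-keto ester creates the C4 quaternary centre under ligand control, and the zinc enolate, which can only be the C10–C5 enolate, is O-triflated in the same flask, so that the C5=C10 alkene and a coupling handle at C10 are fixed together.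

Step 2
Reactants: 4 methyl hydrogen (R)-3-methylglutarate
Product: 6 (4R)-4-methyltetrahydro-2H-pyran-2-one, via hydroxy ester 5 (not isolated)
Conditions: BH3·SMe2, THF, 0 °C → rt; MeOH; then TsOH (cat.), CH2Cl2, rt
Reagents that add atoms: none
Why: Borane reduces the free carboxylic acid and leaves the methyl ester, and the δ-hydroxy ester lactonises under acid catalysis; the C8 stereocentre from the chiral pool is not touched.

Step 3
Reactants: 6 (4R)-4-methyltetrahydro-2H-pyran-2-one; 3 methyl (1S)-1-methyl-3-{[(trifluoromethyl)sulfonyl]oxy}cyclohex-2-ene-1-carboxylate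
Product: 9 methyl (1S)-1-methyl-3-[(3R,4R)-4-methyl-2-oxotetrahydro-2H-pyran-3-yl]cyclohex-2-ene-1-carboxylate, via lithium enolate 7 (not isolated), via chlorozinc enolate 8 (not isolated)
Conditions: 6, LiN(SiMe3)2, THF, −78 °C; ZnCl2, −78 °C → rt; then 3, Pd(dba)2 (cat.), t-Bu3P (cat.), THF, rt → 50 °C; AcOH quench at −78 °C
Reagents that add atoms: none
Why: Palladium-catalysed α-alkenylation of an ester enolate (Negishi-type coupling of the zinc enolate with the alkenyl triflate) forms the C9–C10 bond at the only enolisable position of the lactone; the configuration at C9 in 9 is of no consequence because C9 is re-enolised in step 4.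

Step 4
Reactants: 9 methyl (1S)-1-methyl-3-[(3R,4R)-4-methyl-2-oxotetrahydro-2H-pyran-3-yl]cyclohex-2-ene-1-carboxylate
Product: 11 methyl (1S)-3-[(3S,4R)-3,4-dimethyl-2-oxotetrahydro-2H-pyran-3-yl]-1-methylcyclohex-2-ene-1-carboxylate, via lithium dienolate 10 (not isolated)
Conditions: LiN(i-Pr)2, THF, −78 °C; MeI, DMPU, −78 → −40 °C
Reagents that add atoms: iodomethane CI
Why: Kinetic deprotonation of the doubly activated C9–H gives a dienolate that keeps the C5=C10 alkene, and enolate C-methylation occurs at C9 anti to the C8 methyl, which A(1,2) strain against the C9 alkenyl group forces pseudoaxial, so the C9 quaternary centre is set with the two methyls trans on the lactone ring.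

Step 5
Reactants: 11 methyl (1S)-3-[(3S,4R)-3,4-dimethyl-2-oxotetrahydro-2H-pyran-3-yl]-1-methylcyclohex-2-ene-1-carboxylate
Product: 12 methyl (1S)-3-[(3S,4R)-2-hydroxy-3,4-dimethyltetrahydro-2H-pyran-3-yl]-1-methylcyclohex-2-ene-1-carboxylate (anomer mixture)
Conditions: i-Bu2AlH (1.1 equiv), toluene, −78 °C
Reagents that add atoms: none
Why: Lactone-to-lactol reduction: i-Bu2AlH adds once at −78 °C and the aluminium hemiacetal survives until work-up, while the acyclic methyl ester on the quaternary C4 should react more slowly.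

Step 6
Reactants: 12 methyl (1S)-3-[(3S,4R)-2-hydroxy-3,4-dimethyltetrahydro-2H-pyran-3-yl]-1-methylcyclohex-2-ene-1-carboxylate
Product: 13 methyl (1S)-3-[(3S,4R)-6-hydroxy-3,4-dimethylhex-1-en-3-yl]-1-methylcyclohex-2-ene-1-carboxylate
Conditions: Ph3PCH3Br, KOt-Bu, THF, 0 °C → 50 °C
Reagents that add atoms: methyltriphenylphosphonium bromide C[P+](c1ccccc1)(c1ccccc1)c1ccccc1.[Br-]
Why: Wittig methylenation of the hydroxy aldehyde in equilibrium with the lactol turns C11 into a vinyl carbon and frees the C6 hydroxyl; the aldehyde has no α-hydrogen, so C9 cannot epimerise.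

Step 7
Reactants: 13 methyl (1S)-3-[(3S,4R)-6-hydroxy-3,4-dimethylhex-1-en-3-yl]-1-methylcyclohex-2-ene-1-carboxylate
Product: 15 methyl (1S)-3-[(3R,4S)-1-hydroxy-3,4-dimethyloct-7-en-4-yl]-1-methylcyclohex-2-ene-1-carboxylate, via bis-boryl adduct 14 (not isolated)
Conditions: 9-BBN (2.5 equiv), THF, 0 °C → rt; then vinyl bromide, Pd(dppf)Cl2 (cat.), aq. K3PO4, THF/DMF, 50 °C (sealed)
Reagents that add atoms: vinyl bromide C=CBr
Why: 9-BBN hydroborates only the monosubstituted alkene at its terminal carbon (the hindered trisubstituted ring alkene is inert), and the B-alkyl Suzuki–Miyaura coupling with vinyl bromide extends C11–C12 to the butenyl chain.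

Step 8
Reactants: 15 methyl (1S)-3-[(3R,4S)-1-hydroxy-3,4-dimethyloct-7-en-4-yl]-1-methylcyclohex-2-ene-1-carboxylate
Product: 16 methyl (1S)-3-[(3R,4S)-3,4-dimethyl-1-oxooct-7-en-4-yl]-1-methylcyclohex-2-ene-1-carboxylate
Conditions: DMP, NaHCO3, CH2Cl2, 0 °C → rt
Reagents that add atoms: none
Why: Dess–Martin oxidation converts the primary alcohol into the C6 aldehyde under buffered neutral conditions that leave both alkenes and all stereocentres alone.

Step 9
Reactants: 16 methyl (1S)-3-[(3R,4S)-3,4-dimethyl-1-oxooct-7-en-4-yl]-1-methylcyclohex-2-ene-1-carboxylate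
Product: 17 methyl (1S,5S,6R,8R,8aR)-5-(but-3-en-1-yl)-8-hydroxy-1,5,6-trimethyl-1,2,3,5,6,7,8,8a-octahydronaphthalene-1-carboxylate
Conditions: Me2AlCl (2.2 equiv), CH2Cl2, −78 → −40 °C; cold aq. potassium sodium tartrate quench
Reagents that add atoms: none
Why: Me2AlCl binds the aldehyde oxygen, C5 of the ring-A alkene attacks C6 while the β-hydrogen on C1 passes to oxygen through a six-membered pericyclic array, and the product is held as an aluminium alkoxide with loss of methane, so no proton remains to isomerise the new alkene. The closest known reaction type is the type 2 intramolecular carbonyl-ene cyclisation of aldehydes promoted by methylaluminium chlorides, in which the tether sits on the central carbon of the ene unit. Ring B closes as a six-membered ring, 6-endo with respect to the C5=C10 alkene (both alkene carbons end in the ring) and exo with respect to the carbonyl. C5 is set by the chair-like transition state with the C8 methyl equatorial, the C9 methyl axial and the butenyl chain equatorial, which brings C6 onto the β face of C5 (H5 α, anti to the pseudoaxial 4α-methyl); C6 is set by the need for the carbonyl oxygen to be axial to reach H1β (6β-OH). The step needs attack at C5 and not C10, hydrogen transfer from C1 only, and an untouched terminal alkene: the tertiary character of C10, the quaternary C9 and C4 (no allylic hydrogen there) and the low nucleophilicity of the monosubstituted alkene secure this.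

Step 10
Reactants: 17 methyl (1S,5S,6R,8R,8aR)-5-(but-3-en-1-yl)-8-hydroxy-1,5,6-trimethyl-1,2,3,5,6,7,8,8a-octahydronaphthalene-1-carboxylate
Product: 18 methyl (1S,5S,6R,8R,8aR)-5-(but-3-en-1-yl)-1,5,6-trimethyl-8-[(phenoxycarbonothioyl)oxy]-1,2,3,5,6,7,8,8a-octahydronaphthalene-1-carboxylate
Conditions: PhOC(S)Cl, pyridine, DMAP (cat.), CH2Cl2, 0 °C → rt
Reagents that add atoms: O-phenyl chlorothionoformate S=C(Cl)Oc1ccccc1
Why: Acylation of the axial 6β-hydroxyl with the chlorothionoformate under amine catalysis (first half of the Barton–McCombie deoxygenation) avoids a free alkoxide, which could lactonise onto the cis C4 ester.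

Step 11
Reactants: 18 methyl (1S,5S,6R,8R,8aR)-5-(but-3-en-1-yl)-1,5,6-trimethyl-8-[(phenoxycarbonothioyl)oxy]-1,2,3,5,6,7,8,8a-octahydronaphthalene-1-carboxylate
Product: 19 methyl (1S,5S,6R,8aR)-5-(but-3-en-1-yl)-1,5,6-trimethyl-1,2,3,5,6,7,8,8a-octahydronaphthalene-1-carboxylate
Conditions: Bu3SnH, AIBN (cat.), toluene, 90 °C
Reagents that add atoms: none
Why: Barton–McCombie radical deoxygenation: the stannyl radical adds to the thiocarbonyl, the C6–O bond breaks, and the secondary C6 radical is reduced by Bu3SnH faster than it can add to the remote alkenes.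

Step 12
Reactants: 19 methyl (1S,5S,6R,8aR)-5-(but-3-en-1-yl)-1,5,6-trimethyl-1,2,3,5,6,7,8,8a-octahydronaphthalene-1-carboxylate
Product: 20 methyl (1S,5S,6R,8aR)-1,5,6-trimethyl-5-(3-oxobutyl)-1,2,3,5,6,7,8,8a-octahydronaphthalene-1-carboxylate
Conditions: PdCl2 (cat.), CuCl, O2 (1 atm), DMF/H2O, rt
Reagents that add atoms: water O
Why: Wacker–Tsuji oxidation of the terminal alkene gives the methyl ketone with Markovnikov selectivity; the hindered trisubstituted ring alkene does not engage divalent palladium under these conditions.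

Step 13
Reactants: 20 methyl (1S,5S,6R,8aR)-1,5,6-trimethyl-5-(3-oxobutyl)-1,2,3,5,6,7,8,8a-octahydronaphthalene-1-carboxylate
Product: 21 methyl (1S,5S,6R,8aR)-5-[(3E)-5-ethoxy-3-methyl-5-oxopent-3-en-1-yl]-1,5,6-trimethyl-1,2,3,5,6,7,8,8a-octahydronaphthalene-1-carboxylate
Conditions: (i-PrO)2P(O)CH2CO2Et, NaH, THF, 0 → 50 °C
Reagents that add atoms: ethyl 2-(diisopropoxyphosphoryl)acetate CCOC(=O)CP(=O)(OC(C)C)OC(C)C
Why: Horner–Wadsworth–Emmons olefination of the methyl ketone should favour the (E)-enoate (ester trans to the larger chain, helped by the bulky phosphonate); the minor (Z) isomer is to be removed by chromatography.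

Step 14
Reactants: 21 methyl (1S,5S,6R,8aR)-5-[(3E)-5-ethoxy-3-methyl-5-oxopent-3-en-1-yl]-1,5,6-trimethyl-1,2,3,5,6,7,8,8a-octahydronaphthalene-1-carboxylate
Product: 22 methyl (1S,5S,6R,8aR)-5-[(3E)-5-hydroxy-3-methylpent-3-en-1-yl]-1,5,6-trimethyl-1,2,3,5,6,7,8,8a-octahydronaphthalene-1-carboxylate
Conditions: i-Bu2AlH (2.2 equiv), CH2Cl2, −78 °C
Reagents that add atoms: none
Why: 1,2-Reduction of the unhindered conjugated ethyl ester by i-Bu2AlH gives the allylic alcohol, whereas the methyl ester on the quaternary ring carbon is shielded.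

Step 15
Reactants: 22 methyl (1S,5S,6R,8aR)-5-[(3E)-5-hydroxy-3-methylpent-3-en-1-yl]-1,5,6-trimethyl-1,2,3,5,6,7,8,8a-octahydronaphthalene-1-carboxylate
Product: 23 methyl (1S,5S,6R,8aR)-5-{2-[(2S,3S)-3-(hydroxymethyl)-2-methyloxiran-2-yl]ethyl}-1,5,6-trimethyl-1,2,3,5,6,7,8,8a-octahydronaphthalene-1-carboxylate (CNP0324371.1)
Conditions: Ti(Oi-Pr)4, L-(+)-diethyl tartrate, t-BuOOH, 4 Å MS, CH2Cl2, −20 °C
Reagents that add atoms: tert-butyl hydroperoxide CC(C)(C)OO
Why: Sharpless asymmetric epoxidation: with L-(+)-diethyl tartrate the titanium peroxide delivers oxygen to the face of the (E)-allylic alcohol that gives the (2S,3S)-epoxy alcohol (13S,14S), and the non-allylic ring alkene is not epoxidised.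

Compound list
1 | methyl 3-oxocyclohex-1-ene-1-carboxylate | COC(=O)C1=CC(=O)CCC1 | starting material
2 | methylzinc enolate of methyl (1S)-1-methyl-3-oxocyclohexane-1-carboxylate (C5=C10 enolate) | COC(=O)[C@@]1(C)CCCC(O[Zn]C)=C1 | intermediate
3 | methyl (1S)-1-methyl-3-{[(trifluoromethyl)sulfonyl]oxy}cyclohex-2-ene-1-carboxylate | COC(=O)[C@@]1(C)CCCC(OS(=O)(=O)C(F)(F)F)=C1 | intermediate
4 | methyl hydrogen (R)-3-methylglutarate | OC(=O)C[C@@H](C)CC(=O)OC | starting material
5 | methyl (3R)-5-hydroxy-3-methylpentanoate | OCC[C@@H](C)CC(=O)OC | intermediate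
6 | (4R)-4-methyltetrahydro-2H-pyran-2-one | C[C@@H]1CCOC(=O)C1 | intermediate
7 | lithium enolate of 6 | C[C@@H]1CCOC(O[Li])=C1 | intermediate
8 | chlorozinc enolate of 6 | C[C@@H]1CCOC(O[Zn]Cl)=C1 | intermediate
9 | methyl (1S)-1-methyl-3-[(3R,4R)-4-methyl-2-oxotetrahydro-2H-pyran-3-yl]cyclohex-2-ene-1-carboxylate | COC(=O)[C@@]1(C)CCCC(=C1)[C@@H]2C(=O)OCC[C@H]2C | intermediate
10 | lithium dienolate of 9 (C9=C11 enolate conjugated to C5=C10) | COC(=O)[C@@]1(C)CCCC(=C1)C2=C(O[Li])OCC[C@H]2C | intermediate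
11 | methyl (1S)-3-[(3S,4R)-3,4-dimethyl-2-oxotetrahydro-2H-pyran-3-yl]-1-methylcyclohex-2-ene-1-carboxylate | COC(=O)[C@@]1(C)CCCC(=C1)[C@@]2(C)C(=O)OCC[C@H]2C | intermediate
12 | methyl (1S)-3-[(3S,4R)-2-hydroxy-3,4-dimethyltetrahydro-2H-pyran-3-yl]-1-methylcyclohex-2-ene-1-carboxylate (anomer mixture) | COC(=O)[C@@]1(C)CCCC(=C1)[C@@]2(C)C(O)OCC[C@H]2C | intermediate
13 | methyl (1S)-3-[(3S,4R)-6-hydroxy-3,4-dimethylhex-1-en-3-yl]-1-methylcyclohex-2-ene-1-carboxylate | COC(=O)[C@@]1(C)CCCC(=C1)[C@@](C)(C=C)[C@H](C)CCO | intermediate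
14 | bis-boryl adduct of 13 (9-BBN on C12 and on the C6 oxygen) | COC(=O)[C@@]1(C)CCCC(=C1)[C@@](C)(CCB2C3CCCC2CCC3)[C@H](C)CCOB4C5CCCC4CCC5 | intermediate
15 | methyl (1S)-3-[(3R,4S)-1-hydroxy-3,4-dimethyloct-7-en-4-yl]-1-methylcyclohex-2-ene-1-carboxylate | COC(=O)[C@@]1(C)CCCC(=C1)[C@@](C)(CCC=C)[C@H](C)CCO | intermediate
16 | methyl (1S)-3-[(3R,4S)-3,4-dimethyl-1-oxooct-7-en-4-yl]-1-methylcyclohex-2-ene-1-carboxylate | COC(=O)[C@@]1(C)CCCC(=C1)[C@@](C)(CCC=C)[C@H](C)CC=O | intermediate
17 | methyl (1S,5S,6R,8R,8aR)-5-(but-3-en-1-yl)-8-hydroxy-1,5,6-trimethyl-1,2,3,5,6,7,8,8a-octahydronaphthalene-1-carboxylate | COC(=O)[C@@]1(C)CCC=C2[C@H]1[C@H](O)C[C@@H](C)[C@]2(C)CCC=C | intermediate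
18 | methyl (1S,5S,6R,8R,8aR)-5-(but-3-en-1-yl)-1,5,6-trimethyl-8-[(phenoxycarbonothioyl)oxy]-1,2,3,5,6,7,8,8a-octahydronaphthalene-1-carboxylate | COC(=O)[C@@]1(C)CCC=C2[C@H]1[C@H](OC(=S)Oc3ccccc3)C[C@@H](C)[C@]2(C)CCC=C | intermediate
19 | methyl (1S,5S,6R,8aR)-5-(but-3-en-1-yl)-1,5,6-trimethyl-1,2,3,5,6,7,8,8a-octahydronaphthalene-1-carboxylate | COC(=O)[C@@]1(C)CCC=C2[C@H]1CC[C@@H](C)[C@]2(C)CCC=C | intermediate
20 | methyl (1S,5S,6R,8aR)-1,5,6-trimethyl-5-(3-oxobutyl)-1,2,3,5,6,7,8,8a-octahydronaphthalene-1-carboxylate | COC(=O)[C@@]1(C)CCC=C2[C@H]1CC[C@@H](C)[C@]2(C)CCC(C)=O | intermediate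
21 | methyl (1S,5S,6R,8aR)-5-[(3E)-5-ethoxy-3-methyl-5-oxopent-3-en-1-yl]-1,5,6-trimethyl-1,2,3,5,6,7,8,8a-octahydronaphthalene-1-carboxylate | COC(=O)[C@@]1(C)CCC=C2[C@H]1CC[C@@H](C)[C@]2(C)CC/C(C)=C/C(=O)OCC | intermediate
22 | methyl (1S,5S,6R,8aR)-5-[(3E)-5-hydroxy-3-methylpent-3-en-1-yl]-1,5,6-trimethyl-1,2,3,5,6,7,8,8a-octahydronaphthalene-1-carboxylate | COC(=O)[C@@]1(C)CCC=C2[C@H]1CC[C@@H](C)[C@]2(C)CC/C(C)=C/CO | intermediate
23 | methyl (1S,5S,6R,8aR)-5-{2-[(2S,3S)-3-(hydroxymethyl)-2-methyloxiran-2-yl]ethyl}-1,5,6-trimethyl-1,2,3,5,6,7,8,8a-octahydronaphthalene-1-carboxylate | COC(=O)[C@@]1(C)CCC=C2[C@H]1CC[C@@H](C)[C@]2(C)CC[C@]1(C)O[C@H]1CO | target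

Total step count: 15. Longest linear sequence: 14 steps (steps 1 and 3–15 from 1; equally steps 2–15 from 4).

Steps most likely to fail

Step 9. What may go wrong: attack on the wrong face of C5, transfer of a methyl group from aluminium to the aldehyde, or lactonisation of the new 6β-alkoxide onto the cis C4 ester. Fallback: ring B is closed by an umpoled allylation instead of an ene reaction. Setting out from alcohol 15, allylic hydroxylation at C1 (SeO2 cat., t-BuOOH; C1 is the only allylic position of the ring alkene that carries hydrogen) would give the C1-hydroxy alcohol F1. Selective oxidation of the primary hydroxyl (TEMPO, PhI(OAc)2) would give the hydroxy aldehyde F2, and ClCO2Me with pyridine the allylic carbonate F3. Pd(PPh3)4 with Et2Zn would then turn the C1–C10–C5 allyl unit into an allylzinc that adds through C5 to the C6 aldehyde in a closed chair; the allylic transposition fixes the alkene at C1=C10, and the sequence comes back to the route at 17.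

Step 3. What may go wrong: slow coupling at the hindered zinc enolate, self-condensation of the lactone enolate, or migration of the C5=C10 alkene into conjugation with the lactone under basic conditions. Fallback: the polarity of the partners is reversed. Lactone 6 would be brominated at C9 through its silyl ketene acetal (LiN(SiMe3)2, Me3SiCl; NBS) to the bromolactone F4. Triflate 3 would be borylated (B2pin2, PdCl2(PPh3)2, PPh3, KOPh) to the alkenyl boronate F5. The two would be joined by a Suzuki–Miyaura coupling of the α-bromo carbonyl compound (NiCl2·glyme, bipyridine ligand, K3PO4), which comes back to the route at 9.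

Step 5. What may go wrong: competing hydride attack on the C4 methyl ester, or over-reduction of the lactol to the diol. Fallback: C11 is brought to the aldehyde level through an amide. Setting out from lactone 11, opening with Me2AlN(OMe)Me (from Me3Al and MeNHOMe·HCl) would give the hydroxy N-methoxy-N-methylamide F6. Cp2Zr(H)Cl reduces such amides to aldehydes and leaves esters, and the resulting hydroxy aldehyde closes to lactol 12, where the route is rejoined.

Further compounds
F1 | step 9 | methyl (1S)-4-hydroxy-3-[(3R,4S)-1-hydroxy-3,4-dimethyloct-7-en-4-yl]-1-methylcyclohex-2-ene-1-carboxylate (C1 epimer mixture) | COC(=O)[C@@]1(C)CCC(O)C(=C1)[C@@](C)(CCC=C)[C@H](C)CCO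
F2 | step 9 | methyl (1S)-3-[(3R,4S)-3,4-dimethyl-1-oxooct-7-en-4-yl]-4-hydroxy-1-methylcyclohex-2-ene-1-carboxylate | COC(=O)[C@@]1(C)CCC(O)C(=C1)[C@@](C)(CCC=C)[C@H](C)CC=O
F3 | step 9 | methyl (1S)-3-[(3R,4S)-3,4-dimethyl-1-oxooct-7-en-4-yl]-4-[(methoxycarbonyl)oxy]-1-methylcyclohex-2-ene-1-carboxylate | COC(=O)[C@@]1(C)CCC(OC(=O)OC)C(=C1)[C@@](C)(CCC=C)[C@H](C)CC=O
F4 | step 3 | (4R)-3-bromo-4-methyltetrahydro-2H-pyran-2-one | C[C@@H]1CCOC(=O)C1Br
F5 | step 3 | methyl (1S)-1-methyl-3-(4,4,5,5-tetramethyl-1,3,2-dioxaborolan-2-yl)cyclohex-2-ene-1-carboxylate | COC(=O)[C@@]1(C)CCCC(B2OC(C)(C)C(C)(C)O2)=C1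
F6 | step 5 | methyl (1S)-3-[(2S,3R)-5-hydroxy-1-[methoxy(methyl)amino]-2,3-dimethyl-1-oxopentan-2-yl]-1-methylcyclohex-2-ene-1-carboxylate | COC(=O)[C@@]1(C)CCCC(=C1)[C@@](C)(C(=O)N(C)OC)[C@H](C)CCO
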